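## Retrosynthetic overview

1. The tetrahydrofuran is closed last, by acid-mediated C7–O bond formation in a hexa-ol obtained by LiAlH4 reduction of a lactone acetal.
2. The two adjacent lignan centres come from a three-component conjugate addition–aldol: aryl dithiane anion + (5S)-menthyloxy-2(5H)-furanone (from furfural by photo-oxygenation) + O-benzylisovanillin.
3. The central benzene ring is not bought as an arene. It is grown from symmetric methyl 3,5-dioxocyclohexanecarboxylate by a sultam-controlled Mn(III) oxidative [3+2] annulation with a feruloyl acceptor, then aromatised (I2/MeOH). This fixes the C–C bond between the two oxygens, distinguishes the oxygens (ring O vs OMe) and sets both dihydrofuran centres.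
4. Ring order: dihydrofuran → central benzene ring → tetrahydrofuran.

Assumption: the Mn(III)-generated radical attacks the Cα-si face of the (2S)-sultam enoyl (Oppolzer–Curran model, recalled rather than checked against the original reports); if the sense is opposite, the (2R)-sultam is used and nothing else changes.

## Route

Step 1
Reactants: 1 4-(benzyloxy)-3-methoxybenzaldehyde; 2 malonic acid
Product: 4 (E)-3-[4-(benzyloxy)-3-methoxyphenyl]prop-2-enoic acid, via arylidenemalonic acid 3 (not isolated)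
Conditions: pyridine, piperidine (cat.), 90 °C; aq. HCl
Reagents that add atoms: none
Why: Knoevenagel–Doebner condensation with in-situ decarboxylation gives the E-cinnamic acid.

Step 2
Reactants: 4 (E)-3-[4-(benzyloxy)-3-methoxyphenyl]prop-2-enoic acid; 5 (2S)-bornane-10,2-sultam
Product: 7 N-[(E)-3-(4-benzyloxy-3-methoxyphenyl)prop-2-enoyl]-(2S)-bornane-10,2-sultam, via acid chloride 6 (not isolated)
Conditions: (COCl)2, DMF (cat.), CH2Cl2, rt; then 5, NaH, toluene, 0 °C → rt
Reagents that add atoms: none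
Why: Standard N-acylation of the sodium salt of Oppolzer's sultam with the acid chloride.

Step 3 (key step)
Reactants: 7 N-cinnamoyl sultam; 8 methyl 3,5-dioxocyclohexane-1-carboxylate
Product: 9 methyl (2S,3S)-2-[4-(benzyloxy)-3-methoxyphenyl]-4-oxo-3-[(2S)-bornane-10,2-sultam-N-carbonyl]-2,3,4,5,6,7-hexahydro-1-benzofuran-6-carboxylate (C6 epimer mixture)
Conditions: Mn(OAc)3·2H2O (2.2 equiv), AcOH, 70 °C, N2
Reagents that add atoms: none
Why: Mn(III)-based oxidative free-radical [3+2] annulation: the C2 radical of the symmetric dione adds to Cα of the s-cis enoyl sultam on the face left open by the auxiliary, then the p-alkoxybenzyl radical is oxidised to the cation and closed by the enol oxygen trans to the acyl group, giving (2S,3S); any minor facial isomer is removed by crystallisation after step 4, where the C6 centre no longer exists.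

Step 4
Reactants: 9 annulation product
Product: 10 methyl (2S,3S)-2-[4-(benzyloxy)-3-methoxyphenyl]-4-methoxy-3-[(2S)-bornane-10,2-sultam-N-carbonyl]-2,3-dihydro-1-benzofuran-6-carboxylate
Conditions: I2 (2.2 equiv), MeOH, 60 °C
Reagents that add atoms: methanol (CO)
Why: Iodine–methanol oxidative aromatisation of a 3-alkoxycyclohex-2-enone (methyl enol ether formation, α-iodination, loss of HI) turns the remaining carbonyl into the aryl OMe, with the C6 ester easing dehydrogenation; C2 and C3 are not touched.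

Step 5
Reactants: 10 aromatised imide ester
Product: 11 [(2S,3R)-2-[4-(benzyloxy)-3-methoxyphenyl]-3-(hydroxymethyl)-4-methoxy-2,3-dihydro-1-benzofuran-6-yl]methanol
Conditions: LiAlH4, THF, 0 °C → rt
Reagents that add atoms: none
Why: Hydride reduction cleaves the N-acyl sultam to the primary alcohol (auxiliary recovered) and reduces the aryl ester, faster than any C3 enolisation; the C3 descriptor changes to R by CIP priority only.

Step 6
Reactants: 11 diol
Product: 12 (2S,3R)-2-[4-(benzyloxy)-3-methoxyphenyl]-3-(hydroxymethyl)-4-methoxy-2,3-dihydro-1-benzofuran-6-carbaldehyde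
Conditions: MnO2 (activated), CH2Cl2, rt
Reagents that add atoms: none
Why: Chemoselective MnO2 oxidation of the benzylic alcohol; the aliphatic primary alcohol is inert.

Step 7
Reactants: 12 hydroxy aldehyde
Product: 13 [(2S,3R)-2-[4-(benzyloxy)-3-methoxyphenyl]-6-(1,3-dithian-2-yl)-4-methoxy-2,3-dihydro-1-benzofuran-3-yl]methanol
Conditions: HS(CH2)3SH (1.2 equiv), I2 (10 mol%), CH2Cl2, rt
Reagents that add atoms: propane-1,3-dithiol (SCCCS)
Why: Mild iodine-catalysed dithioacetalisation of the aryl aldehyde (Corey–Seebach umpolung precursor), gentle enough for the benzylic aryl ether.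

Step 8
Reactants: 14 furfural
Product: 16 5-hydroxyfuran-2(5H)-one, via furfural endoperoxide 15 (not isolated)
Conditions: O2, hν (visible), rose bengal (cat.), MeOH, rt
Reagents that add atoms: dioxygen (O=O)
Why: Singlet-oxygen [4+2] photo-oxygenation breaks the furan aromaticity and methanolysis expels the formyl carbon as methyl formate, leaving the γ-hydroxybutenolide.

Step 9
Reactants: 16 5-hydroxyfuran-2(5H)-one; 17 (+)-menthol
Product: 19 (5S)-5-[(1S,2R,5S)-menthyloxy]furan-2(5H)-one, via (5R)-epimer 18 (not isolated)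
Conditions: CSA (cat.), toluene, reflux (Dean–Stark); crystallisation from petroleum ether with acid-catalysed equilibration of the mother liquor
Reagents that add atoms: none
Why: Acid-catalysed acetalisation followed by crystallisation-induced epimerisation at the acetal carbon (Feringa's butenolide, enantiomeric series) gives the single (5S) diastereomer.

Step 10
Reactants: 13 hydroxy dithiane; 19 (5S)-menthyloxyfuranone; 20 3-(benzyloxy)-4-methoxybenzaldehyde
Product: 23 (3R,4S,5S)-3-[(3-benzyloxy-4-methoxyphenyl)(hydroxy)methyl]-4-{2-[(2S,3R)-2-(4-benzyloxy-3-methoxyphenyl)-3-(hydroxymethyl)-4-methoxy-2,3-dihydro-1-benzofuran-6-yl]-1,3-dithian-2-yl}-5-[(1S,2R,5S)-menthyloxy]dihydrofuran-2(3H)-one (carbinol epimer mixture), via dilithiated dithiane 21 (not isolated), via lithium lactone enolate 22 (not isolated)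
Conditions: n-BuLi (2.1 equiv), THF, −78 °C; 19, −78 °C; 20, −78 °C; aq. NH4Cl
Reagents that add atoms: none
Why: Tandem conjugate addition–aldol: the dithiane anion adds to C4 of the butenolide anti to the menthyloxy group and the enolate takes the aldehyde anti to the new C4 substituent, giving the 3,4-trans lactone; the carbinol centre is left uncontrolled because step 13 erases it.

Step 11
Reactants: 23 tandem adduct
Product: 24 (3R,4S,5S)-3-[hydroxy(3-hydroxy-4-methoxyphenyl)methyl]-4-{[(2S,3R)-2-(4-hydroxy-3-methoxyphenyl)-3-(hydroxymethyl)-4-methoxy-2,3-dihydro-1-benzofuran-6-yl]methyl}-5-[(1S,2R,5S)-menthyloxy]dihydrofuran-2(3H)-one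
Conditions: Raney Ni (W-2), EtOH, reflux
Reagents that add atoms: none
Why: Raney nickel hydrogenolysis cleaves both C–S bonds and, as in related hydroxy-lignan lactone syntheses, both aryl benzyl ethers, while the benzylic carbinol and ring ethers react more slowly; no stereocentre is involved.

Step 12
Reactants: 24 lactone acetal
Product: 25 (2S,3S)-2-[hydroxy(3-hydroxy-4-methoxyphenyl)methyl]-3-{[(2S,3R)-2-(4-hydroxy-3-methoxyphenyl)-3-(hydroxymethyl)-4-methoxy-2,3-dihydro-1-benzofuran-6-yl]methyl}butane-1,4-diol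
Conditions: LiAlH4, THF, 0 °C → rt; Rochelle salt
Reagents that add atoms: none
Why: Hydride reduction of the pseudo-ester takes the lactone carbonyl and the acetal carbon (via the released aldehyde) to two CH2OH groups and expels menthol, without epimerising the adjacent centres.

Step 13
Reactants: 25 hexa-ol
Product: 26 target, (2S,3R)-dihydrobenzofuran linked to the (2R,3S,4S)-tetrahydrofuran
Conditions: CSA (0.1 equiv), MeCN–THF, 0 °C → rt, stopped at full conversion
Reagents that add atoms: none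
Why: Acid-catalysed cyclodehydration (SN1 through the p-methoxybenzylic cation, 5-exo capture by the C9' hydroxyl) gives the 2,3-trans tetrahydrofuran from either carbinol epimer, setting C2 as R; mild kinetic conditions favour O-closure over Friedel–Crafts closure onto the electron-rich central ring.

## Compound list

1 | 4-(benzyloxy)-3-methoxybenzaldehyde | O=Cc1ccc(OCc2ccccc2)c(OC)c1 | starting material
2 | malonic acid | OC(=O)CC(=O)O | starting material
3 | 2-[4-(benzyloxy)-3-methoxybenzylidene]malonic acid | OC(=O)C(=Cc1ccc(OCc2ccccc2)c(OC)c1)C(=O)O | intermediate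
4 | (E)-3-[4-(benzyloxy)-3-methoxyphenyl]prop-2-enoic acid | OC(=O)/C=C/c1ccc(OCc2ccccc2)c(OC)c1 | intermediate
5 | (2S)-bornane-10,2-sultam [(1R)-(+)-2,10-camphorsultam] | CC1(C)[C@H]2CC[C@@]13CS(=O)(=O)N[C@H]3C2 | starting material
6 | (E)-3-[4-(benzyloxy)-3-methoxyphenyl]prop-2-enoyl chloride | ClC(=O)/C=C/c1ccc(OCc2ccccc2)c(OC)c1 | intermediate
7 | N-[(E)-3-(4-benzyloxy-3-methoxyphenyl)prop-2-enoyl]-(2S)-bornane-10,2-sultam | O=C(/C=C/c1ccc(OCc2ccccc2)c(OC)c1)N1[C@H]2C[C@@H]3CC[C@@]2(CS1(=O)=O)C3(C)C | intermediate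
8 | methyl 3,5-dioxocyclohexane-1-carboxylate | COC(=O)C1CC(=O)CC(=O)C1 | starting material
9 | methyl (2S,3S)-2-[4-(benzyloxy)-3-methoxyphenyl]-4-oxo-3-(sultam-N-carbonyl)-2,3,4,5,6,7-hexahydro-1-benzofuran-6-carboxylate (C6 epimers) | COC(=O)C1CC(=O)C2=C(C1)O[C@H](c1ccc(OCc3ccccc3)c(OC)c1)[C@H]2C(=O)N1[C@H]2C[C@@H]3CC[C@@]2(CS1(=O)=O)C3(C)C | intermediate
10 | methyl (2S,3S)-2-[4-(benzyloxy)-3-methoxyphenyl]-4-methoxy-3-(sultam-N-carbonyl)-2,3-dihydro-1-benzofuran-6-carboxylate | COC(=O)c1cc(OC)c2c(c1)O[C@H](c1ccc(OCc3ccccc3)c(OC)c1)[C@H]2C(=O)N1[C@H]2C[C@@H]3CC[C@@]2(CS1(=O)=O)C3(C)C | intermediate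
11 | [(2S,3R)-2-[4-(benzyloxy)-3-methoxyphenyl]-3-(hydroxymethyl)-4-methoxy-2,3-dihydro-1-benzofuran-6-yl]methanol | OCc1cc(OC)c2c(c1)O[C@H](c1ccc(OCc3ccccc3)c(OC)c1)[C@H]2CO | intermediate
12 | (2S,3R)-2-[4-(benzyloxy)-3-methoxyphenyl]-3-(hydroxymethyl)-4-methoxy-2,3-dihydro-1-benzofuran-6-carbaldehyde | O=Cc1cc(OC)c2c(c1)O[C@H](c1ccc(OCc3ccccc3)c(OC)c1)[C@H]2CO | intermediate
13 | [(2S,3R)-2-[4-(benzyloxy)-3-methoxyphenyl]-6-(1,3-dithian-2-yl)-4-methoxy-2,3-dihydro-1-benzofuran-3-yl]methanol | S1CCCSC1c1cc(OC)c2c(c1)O[C@H](c1ccc(OCc3ccccc3)c(OC)c1)[C@H]2CO | intermediate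
14 | furfural | O=Cc1ccco1 | starting material
15 | 2,3,7-trioxabicyclo[2.2.1]hept-5-ene-1-carbaldehyde (furfural endoperoxide) | O=CC12C=CC(OO1)O2 | intermediate
16 | 5-hydroxyfuran-2(5H)-one (racemic) | OC1OC(=O)C=C1 | intermediate
17 | (+)-menthol, (1S,2R,5S) | C[C@H]1CC[C@@H]([C@H](C1)O)C(C)C | starting material
18 | (5R)-5-[(1S,2R,5S)-menthyloxy]furan-2(5H)-one | O=C1C=C[C@H](O[C@H]2C[C@@H](C)CC[C@@H]2C(C)C)O1 | intermediate
19 | (5S)-5-[(1S,2R,5S)-menthyloxy]furan-2(5H)-one | O=C1C=C[C@@H](O[C@H]2C[C@@H](C)CC[C@@H]2C(C)C)O1 | intermediate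
20 | 3-(benzyloxy)-4-methoxybenzaldehyde | O=Cc1ccc(OC)c(OCc2ccccc2)c1 | starting material
21 | dilithium salt of 13 (lithium alkoxide, 2-lithio-1,3-dithiane) | [Li+].[Li+].S1CCCS[C-]1c1cc(OC)c2c(c1)O[C@H](c1ccc(OCc3ccccc3)c(OC)c1)[C@H]2C[O-] | intermediate
22 | dilithium (4S,5S)-lactone enolate from 1,4-addition of 21 to 19 | [Li+].[Li+].[O-]C1=C[C@H](C2(SCCCS2)c2cc(OC)c3c(c2)O[C@H](c2ccc(OCc4ccccc4)c(OC)c2)[C@H]3C[O-])[C@@H](O[C@H]2C[C@@H](C)CC[C@@H]2C(C)C)O1 | intermediate
23 | (3R,4S,5S)-dithianyl aldol lactone acetal (carbinol epimers) | O=C1O[C@H](O[C@H]2C[C@@H](C)CC[C@@H]2C(C)C)[C@@H](C2(SCCCS2)c2cc(OC)c3c(c2)O[C@H](c2ccc(OCc4ccccc4)c(OC)c2)[C@H]3CO)[C@@H]1C(O)c1ccc(OC)c(OCc2ccccc2)c1 | intermediate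
24 | (3R,4S,5S)-desulfurised, debenzylated lactone acetal (carbinol epimers) | O=C1O[C@H](O[C@H]2C[C@@H](C)CC[C@@H]2C(C)C)[C@@H](Cc2cc(OC)c3c(c2)O[C@H](c2ccc(O)c(OC)c2)[C@H]3CO)[C@@H]1C(O)c1ccc(OC)c(O)c1 | intermediate
25 | (2S,3S)-hexa-ol (carbinol epimers) | OC[C@@H](Cc1cc(OC)c2c(c1)O[C@H](c1ccc(O)c(OC)c1)[C@H]2CO)[C@@H](CO)C(O)c1ccc(OC)c(O)c1 | intermediate
26 | CNP0242386.1 | COc1ccc([C@@H]2OC[C@@H](Cc3cc(OC)c4c(c3)O[C@H](c3ccc(O)c(OC)c3)[C@H]4CO)[C@H]2CO)cc1O | target

## Step count and risks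

Total steps: 13. Longest linear sequence: 11 (steps 1–7 and 10–13, from 1); steps 8–9 are a two-step side branch.

Most likely to fail:

Step 3 (yield or facial control of the desymmetrising annulation). Fallback, setting out from 4 and 8 and rejoining at 11: drop the auxiliary and resolve instead. Acid 4 is esterified (MeOH, H2SO4) to methyl (E)-3-[4-(benzyloxy)-3-methoxyphenyl]prop-2-enoate F1. F1 is annulated with 8 under Mn(OAc)3/Cu(OAc)2 in AcOH to the racemic trans keto diester F2, which is aromatised with I2/MeOH to the dimethyl 4-methoxy-2,3-dihydrobenzofuran-3,6-dicarboxylate F3. F3 is resolved by preparative chromatography on a chiral stationary phase, and its (2S,3S) enantiomer is reduced with LiAlH4 to 11.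

Step 4 (acidic methanol may open the benzylic vinylogous ester before aromatisation). Fallback, from 9 back to 10: separate dehydrogenation from methylation and avoid nucleophilic solvent. Pd(DMSO)2(TFA)2-catalysed aerobic dehydrogenation (O2, EtOAc, 80 °C) gives the phenol methyl (2S,3S)-2-[4-(benzyloxy)-3-methoxyphenyl]-4-hydroxy-3-(sultam-N-carbonyl)-2,3-dihydro-1-benzofuran-6-carboxylate F4. F4 is O-methylated under neutral Mitsunobu conditions (MeOH, PPh3, DIAD) to 10, avoiding base-induced ring opening at C3.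

Step 11 (incomplete debenzylation, or over-reduction of the benzylic C–O bonds, by Raney Ni). Fallback, from 23 to 26: split the two reductive tasks and debenzylate last. Nickel boride (NiCl2·6H2O, NaBH4, MeOH–THF, 0 °C) removes only the dithiane to give the dibenzyl lactone acetal F5. LiAlH4 gives the dibenzyl tetra-ol F6, CSA closes the tetrahydrofuran to the dibenzyl ether of the target F7, and brief transfer hydrogenolysis (Pd/C, 1,4-cyclohexadiene, EtOAc–MeOH) gives 26.

## Further compounds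

F1 | step 3 | methyl (E)-3-[4-(benzyloxy)-3-methoxyphenyl]prop-2-enoate | COC(=O)/C=C/c1ccc(OCc2ccccc2)c(OC)c1
F2 | step 3 | dimethyl trans-2-[4-(benzyloxy)-3-methoxyphenyl]-4-oxo-2,3,4,5,6,7-hexahydro-1-benzofuran-3,6-dicarboxylate, racemic (2S,3S enantiomer drawn, C6 epimers) | COC(=O)C1CC(=O)C2=C(C1)O[C@H](c1ccc(OCc3ccccc3)c(OC)c1)[C@H]2C(=O)OC
F3 | step 3 | dimethyl (2S,3S)-2-[4-(benzyloxy)-3-methoxyphenyl]-4-methoxy-2,3-dihydro-1-benzofuran-3,6-dicarboxylate (formed racemic, used after resolution) | COC(=O)c1cc(OC)c2c(c1)O[C@H](c1ccc(OCc3ccccc3)c(OC)c1)[C@H]2C(=O)OC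
F4 | step 4 | methyl (2S,3S)-2-[4-(benzyloxy)-3-methoxyphenyl]-4-hydroxy-3-(sultam-N-carbonyl)-2,3-dihydro-1-benzofuran-6-carboxylate | COC(=O)c1cc(O)c2c(c1)O[C@H](c1ccc(OCc3ccccc3)c(OC)c1)[C@H]2C(=O)N1[C@H]2C[C@@H]3CC[C@@]2(CS1(=O)=O)C3(C)C
F5 | step 11 | (3R,4S,5S)-desulfurised lactone acetal, both benzyl ethers retained | O=C1O[C@H](O[C@H]2C[C@@H](C)CC[C@@H]2C(C)C)[C@@H](Cc2cc(OC)c3c(c2)O[C@H](c2ccc(OCc4ccccc4)c(OC)c2)[C@H]3CO)[C@@H]1C(O)c1ccc(OC)c(OCc2ccccc2)c1
F6 | step 11 | (2S,3S)-dibenzyl tetra-ol | OC[C@@H](Cc1cc(OC)c2c(c1)O[C@H](c1ccc(OCc3ccccc3)c(OC)c1)[C@H]2CO)[C@@H](CO)C(O)c1ccc(OC)c(OCc2ccccc2)c1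
F7 | step 11 | di-O-benzyl ether of 26 | COc1ccc([C@@H]2OC[C@@H](Cc3cc(OC)c4c(c3)O[C@H](c3ccc(OCc5ccccc5)c(OC)c3)[C@H]4CO)[C@H]2CO)cc1OCc1ccccc1
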